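**Retrosynthetic overview** (benzofuranone numbering: O-1, C-2 aryl, C-3 methyl, C-3a allyl, C-4 to C-7, C-7a; ring A = dihydrofuran, ring B = cyclohexadienone)
- Ring B is opened at C-5–C-6 and C-4=C-5 as a Horner–Wadsworth–Emmons [5+1] annulation, with C-5 coming from a methoxymethylphosphonate; ring A is opened at C-3a–C-7a as an intramolecular Michael addition. Both lead back to the acyclic formyl alkoxypropiolate 15.
- Enabling feature: the C-6 carbonyl of ring B lies between the enol-ether carbon C-5 (OMe, with C-4 a CH) and C-7=C-7a, whose β-carbon C-7a carries the ring-A oxygen O-1. So C-7a and C-6 are the two electrophilic ends of an O-1-bound alkoxypropiolate, C-3a is the α-carbon of an aldehyde (C-4), and C-5 is a one-carbon linchpin whose phosphorus removes the aldehyde oxygen.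
- Order of ring formation in one flask: ring A first (C-3a–C-7a, sets the quaternary centre), then ring B (C-5–C-6, then C-4=C-5).
- C-2/C-3 come from a catalytic asymmetric (Z)-crotylboration of 3,4,5-trimethoxybenzaldehyde; the allyl group from a lactone enolate allylation; the O-1 tether from Greene's alkynyl ether synthesis.

Key step: step 10

Remark: the allyl-bearing carbon of 8–15 is carried as an epimer mixture, because it is re-formed from an enolate in step 10.

Step 1
Reactants: 1 3,4,5-trimethoxybenzaldehyde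
Product: 3 (1R,2S)-2-methyl-1-(3,4,5-trimethoxyphenyl)but-3-en-1-ol, via pinacol borate ester 2 (not isolated)
Conditions: (Z)-crotylboronic acid pinacol ester (1.3 equiv), (R)-3,3'-bis(2,4,6-triisopropylphenyl)-1,1'-binaphthyl-2,2'-diyl hydrogen phosphate [(R)-TRIP, 5 mol %], toluene, −30 °C; aq. NaHCO3 work-up
Reagents that add atoms: (Z)-crotylboronic acid pinacol ester, C/C=C\CB1OC(C)(C)C(C)(C)O1
Why: Chiral phosphoric acid catalysed crotylboration (Antilla type) through a closed chair transition state; the Z-crotyl geometry sets the syn aryl/methyl relationship (C-2/C-3 of the target) and the (R)-catalyst is expected to give the 1R carbinol (the antipodal catalyst would be used if the sense proved opposite).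

Step 2
Reactants: 3 (1R,2S)-2-methyl-1-(3,4,5-trimethoxyphenyl)but-3-en-1-ol
Product: 5 (1R,2S)-2-methyl-1-(3,4,5-trimethoxyphenyl)butane-1,4-diol, via bis(9-BBN) adduct 4 (not isolated)
Conditions: 9-BBN (2.5 equiv), THF, 0 → 23 °C; then NaOH, H2O2, 0 °C
Reagents that add atoms: hydrogen peroxide, OO
Why: Anti-Markovnikov hydroboration of the terminal alkene (one equivalent of borane is taken up by the hydroxyl group) and oxidation of the C–B bond, which leaves both stereocentres untouched.

Step 3
Reactants: 5 (1R,2S)-2-methyl-1-(3,4,5-trimethoxyphenyl)butane-1,4-diol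
Product: 7 (4S,5R)-4-methyl-5-(3,4,5-trimethoxyphenyl)oxolan-2-one, via lactol 6 (not isolated)
Conditions: 2,2,6,6-tetramethylpiperidine-1-oxyl (TEMPO, 10 mol %), PhI(OAc)2 (2.5 equiv), CH2Cl2, 23 °C
Reagents that add atoms: none
Why: TEMPO/PhI(OAc)2 oxidative lactonisation, in which the primary alcohol is oxidised selectively, the aldehyde closes to lactol 6 with the benzylic hydroxyl and is oxidised on to the cis γ-lactone.

Step 4
Reactants: 7 (4S,5R)-4-methyl-5-(3,4,5-trimethoxyphenyl)oxolan-2-one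
Product: 8 (4S,5R)-4-methyl-3-(prop-2-en-1-yl)-5-(3,4,5-trimethoxyphenyl)oxolan-2-one
Conditions: LiN(iPr)2 (1.1 equiv), THF, −78 °C; allyl bromide, −78 → −20 °C
Reagents that add atoms: allyl bromide, C=CCBr
Why: Lactone enolate alkylation, with the allyl group entering mainly trans to the neighbouring methyl; the configuration of this centre is irrelevant because it is re-formed in step 10.

Step 5
Reactants: 8 (4S,5R)-4-methyl-3-(prop-2-en-1-yl)-5-(3,4,5-trimethoxyphenyl)oxolan-2-one
Product: 9 (1R,2S)-3-(hydroxymethyl)-2-methyl-1-(3,4,5-trimethoxyphenyl)hex-5-en-1-ol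
Conditions: LiAlH4, THF, 0 °C
Reagents that add atoms: none
Why: Hydride reduction of the lactone to the 1,4-diol, which frees O-1 and puts C-4 at the alcohol level.

Step 6
Reactants: 9 (1R,2S)-3-(hydroxymethyl)-2-methyl-1-(3,4,5-trimethoxyphenyl)hex-5-en-1-ol
Product: 10 (1R,2S)-2-methyl-3-{[(triisopropylsilyl)oxy]methyl}-1-(3,4,5-trimethoxyphenyl)hex-5-en-1-ol
Conditions: triisopropylsilyl chloride (1.05 equiv), imidazole, CH2Cl2, 0 °C
Reagents that add atoms: triisopropylsilyl chloride, CC(C)[Si](Cl)(C(C)C)C(C)C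
Why: Selective silylation of the primary hydroxyl over the hindered benzylic one; the bulky silyl group is chosen to resist O-to-O migration under the basic conditions of step 7.

Step 7
Reactants: 10 (1R,2S)-2-methyl-3-{[(triisopropylsilyl)oxy]methyl}-1-(3,4,5-trimethoxyphenyl)hex-5-en-1-ol
Product: 13 methyl 3-{[(1R,2S)-2-methyl-3-{[(triisopropylsilyl)oxy]methyl}-1-(3,4,5-trimethoxyphenyl)hex-5-en-1-yl]oxy}prop-2-ynoate, via dichlorovinyl ether 11 (not isolated), via lithium alkynyl ether 12 (not isolated)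
Conditions: KH (2 equiv), THF, 0 °C; trichloroethylene (1.2 equiv), 23 °C; then n-BuLi (2.4 equiv), −78 → −40 °C; ClCO2Me, −78 °C
Reagents that add atoms: trichloroethylene, ClC=C(Cl)Cl; methyl chloroformate, COC(=O)Cl
Why: Greene alkynyl ether synthesis: the alkoxide adds to dichloroacetylene formed in situ to give the (E)-dichlorovinyl ether 11, n-BuLi effects dehydrochlorination and chlorine–lithium exchange to the alkoxyacetylide 12, and C-acylation gives the alkoxypropiolate with C-7a, C-7 and C-6 in place.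

Step 8
Reactants: 13 methyl 3-{[(1R,2S)-2-methyl-3-{[(triisopropylsilyl)oxy]methyl}-1-(3,4,5-trimethoxyphenyl)hex-5-en-1-yl]oxy}prop-2-ynoate
Product: 14 methyl 3-{[(1R,2S)-3-(hydroxymethyl)-2-methyl-1-(3,4,5-trimethoxyphenyl)hex-5-en-1-yl]oxy}prop-2-ynoate
Conditions: HF·pyridine, pyridine, THF, 0 → 23 °C
Reagents that add atoms: none
Why: Fluoride-mediated desilylation under buffered conditions intended to spare the acid-sensitive benzylic alkynyl ether.

Step 9
Reactants: 14 methyl 3-{[(1R,2S)-3-(hydroxymethyl)-2-methyl-1-(3,4,5-trimethoxyphenyl)hex-5-en-1-yl]oxy}prop-2-ynoate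
Product: 15 methyl 3-{[(1R,2S)-3-formyl-2-methyl-1-(3,4,5-trimethoxyphenyl)hex-5-en-1-yl]oxy}prop-2-ynoate
Conditions: Dess–Martin periodinane, pyridine, CH2Cl2, 0 °C
Reagents that add atoms: none
Why: Dess–Martin oxidation of the primary alcohol to the aldehyde (C-4) under non-basic conditions, so that no enolate forms before step 10.

Step 10
Reactants: 15 methyl 3-{[(1R,2S)-3-formyl-2-methyl-1-(3,4,5-trimethoxyphenyl)hex-5-en-1-yl]oxy}prop-2-ynoate
Product: 18 (2R,3S,3aS)-5-methoxy-3-methyl-3a-(prop-2-en-1-yl)-2-(3,4,5-trimethoxyphenyl)-3,3a-dihydro-1-benzofuran-6(2H)-one, via Michael adduct 16 (not isolated), via lithium alkoxide adduct 17 (not isolated)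
Conditions: (a) t-BuOK (0.2 equiv), THF, −20 → 0 °C; (b) solution cannulated into (EtO)2P(O)CH(Li)OMe (2.6 equiv, from (EtO)2P(O)CH2OMe and LiN(iPr)2), THF, −78 → 23 °C; aq. NH4Cl
Reagents that add atoms: diethyl (methoxymethyl)phosphonate, CCOP(=O)(COC)OCC
Why: Catalytic t-BuOK forms the equilibrating enolates of the α-branched aldehyde 15, and C-3a adds to C-7a, the oxygen-bearing β-carbon of the alkoxypropiolate, in an intramolecular Michael addition; protonation of the allenolate from the side remote from the new quaternary carbon should give 16 with the ester cis to C-3a, after which the lithiated α-methoxyphosphonate adds to the neopentyl aldehyde (17), its α-phosphonyl carbanion (formed by a further equivalent of base) is acylated by the cis ester to make C-5–C-6, and the β-oxido β-ketophosphonate collapses by Horner–Wadsworth–Emmons elimination to the C-4=C-5 enol ether. The closest known reaction types are base-mediated carbocyclisations of carbonyl compounds onto ynoates and the phosphonate acylation/intramolecular Horner–Wadsworth–Emmons annulation of 1,5-dicarbonyl compounds to cyclohexenones. Ring A closes 5-exo-dig at C-3a–C-7a, and ring B closes 6-exo-trig at C-5–C-6 by acyl substitution, with the olefination then taking place inside the ring so that the aldehyde oxygen leaves as phosphate and C-4 ends as CH. The only new stereocentre, C-3a, is set in the Michael step under Curtin–Hammett conditions: with C-2 perpendicular to the enolate plane as ring A forms, the C-3 methyl should prefer to lie next to C-4, whose cis substituent is H (small allylic 1,3-strain), and not next to the allyl CH2 (larger 1,2-strain), which places the formyl group cis and the allyl group trans to the methyl (3aS). The step needs C-cyclisation at C-3a, the cis acrylate geometry and acylation at C-5 only: C-3a is the single enolisable position and only the five-membered mode is geometrically open, the quaternary aldehyde 16 cannot enolise, and C-5 is the only carbanion present in stage (b).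

**Compound list**
1 | 3,4,5-trimethoxybenzaldehyde | COc1cc(C=O)cc(OC)c1OC | starting material
2 | 2-{[(1R,2S)-2-methyl-1-(3,4,5-trimethoxyphenyl)but-3-en-1-yl]oxy}-4,4,5,5-tetramethyl-1,3,2-dioxaborolane | CC1(C)OB(O[C@@H](c2cc(OC)c(OC)c(OC)c2)[C@H](C=C)C)OC1(C)C | intermediate
3 | (1R,2S)-2-methyl-1-(3,4,5-trimethoxyphenyl)but-3-en-1-ol | O[C@@H](c1cc(OC)c(OC)c(OC)c1)[C@H](C=C)C | intermediate
4 | 9-{(3S,4R)-4-[(9-borabicyclo[3.3.1]nonan-9-yl)oxy]-3-methyl-4-(3,4,5-trimethoxyphenyl)butyl}-9-borabicyclo[3.3.1]nonane | B1(C2CCCC1CCC2)O[C@@H](c3cc(OC)c(OC)c(OC)c3)[C@H](CCB3C4CCCC3CCC4)C | intermediate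
5 | (1R,2S)-2-methyl-1-(3,4,5-trimethoxyphenyl)butane-1,4-diol | O[C@@H](c1cc(OC)c(OC)c(OC)c1)[C@H](CCO)C | intermediate
6 | (4S,5R)-4-methyl-5-(3,4,5-trimethoxyphenyl)oxolan-2-ol (anomers) | O1[C@@H](c2cc(OC)c(OC)c(OC)c2)[C@H](CC1O)C | intermediate
7 | (4S,5R)-4-methyl-5-(3,4,5-trimethoxyphenyl)oxolan-2-one | O1[C@@H](c2cc(OC)c(OC)c(OC)c2)[C@H](CC1=O)C | intermediate
8 | (4S,5R)-4-methyl-3-(prop-2-en-1-yl)-5-(3,4,5-trimethoxyphenyl)oxolan-2-one (C-3 epimers, mainly 3,4-trans) | O1[C@@H](c2cc(OC)c(OC)c(OC)c2)[C@H](C(CC=C)C1=O)C | intermediate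
9 | (1R,2S)-3-(hydroxymethyl)-2-methyl-1-(3,4,5-trimethoxyphenyl)hex-5-en-1-ol (C-3 epimers) | O[C@@H](c1cc(OC)c(OC)c(OC)c1)[C@H](C(CC=C)CO)C | intermediate
10 | (1R,2S)-2-methyl-3-{[(triisopropylsilyl)oxy]methyl}-1-(3,4,5-trimethoxyphenyl)hex-5-en-1-ol (C-3 epimers) | O[C@@H](c1cc(OC)c(OC)c(OC)c1)[C@H](C(CC=C)CO[Si](C(C)C)(C(C)C)C(C)C)C | intermediate
11 | (E)-1,2-dichlorovinyl ether of 10 | Cl/C=C(/Cl)O[C@@H](c1cc(OC)c(OC)c(OC)c1)[C@H](C(CC=C)CO[Si](C(C)C)(C(C)C)C(C)C)C | intermediate
12 | lithium acetylide of the ethynyl ether of 10 | [Li]C#CO[C@@H](c1cc(OC)c(OC)c(OC)c1)[C@H](C(CC=C)CO[Si](C(C)C)(C(C)C)C(C)C)C | intermediate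
13 | methyl 3-{[(1R,2S)-2-methyl-3-{[(triisopropylsilyl)oxy]methyl}-1-(3,4,5-trimethoxyphenyl)hex-5-en-1-yl]oxy}prop-2-ynoate (C-3 epimers) | COC(=O)C#CO[C@@H](c1cc(OC)c(OC)c(OC)c1)[C@H](C(CC=C)CO[Si](C(C)C)(C(C)C)C(C)C)C | intermediate
14 | methyl 3-{[(1R,2S)-3-(hydroxymethyl)-2-methyl-1-(3,4,5-trimethoxyphenyl)hex-5-en-1-yl]oxy}prop-2-ynoate (C-3 epimers) | COC(=O)C#CO[C@@H](c1cc(OC)c(OC)c(OC)c1)[C@H](C(CC=C)CO)C | intermediate
15 | methyl 3-{[(1R,2S)-3-formyl-2-methyl-1-(3,4,5-trimethoxyphenyl)hex-5-en-1-yl]oxy}prop-2-ynoate (C-3 epimers) | COC(=O)C#CO[C@@H](c1cc(OC)c(OC)c(OC)c1)[C@H](C(CC=C)C=O)C | intermediate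
16 | methyl (2E)-2-[(3R,4S,5R)-3-formyl-4-methyl-3-(prop-2-en-1-yl)-5-(3,4,5-trimethoxyphenyl)oxolan-2-ylidene]acetate | C=CC[C@]1(C=O)/C(=C\C(=O)OC)O[C@@H](c2cc(OC)c(OC)c(OC)c2)[C@H]1C | intermediate
17 | lithium alkoxide of the adduct of 16 with lithiated diethyl (methoxymethyl)phosphonate at the formyl group | C=CC[C@]1(C([O-])C(OC)P(=O)(OCC)OCC)/C(=C\C(=O)OC)O[C@@H](c2cc(OC)c(OC)c(OC)c2)[C@H]1C.[Li+] | intermediate
18 | (2R,3S,3aS)-5-methoxy-3-methyl-3a-(prop-2-en-1-yl)-2-(3,4,5-trimethoxyphenyl)-3,3a-dihydro-1-benzofuran-6(2H)-one | C=CC[C@]12C=C(OC)C(=O)C=C1O[C@@H](c1cc(OC)c(OC)c(OC)c1)[C@H]2C | target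

Total step count: 10. Longest linear sequence: 10 steps from 3,4,5-trimethoxybenzaldehyde.

**Steps most likely to fail**

Step 10. The phosphonate carbanion may be used up unproductively: after adding to the neopentyl aldehyde, the adduct may lactonise or eliminate instead of closing ring B. The fallback separates the two stages and masks the aldehyde. It sets out from 16, isolated after stage (a). HC(OMe)3, pyridinium p-toluenesulfonate, MeOH gives the dimethyl acetal of 16 F1. (EtO)2P(O)CH(Li)OMe (2.2 equiv), THF, −78 → 0 °C then acylates at the ester to give the β-ketophosphonate acetal F2. Pyridinium p-toluenesulfonate in acetone/H2O releases the formyl β-ketophosphonate F3. LiCl, DBU, MeCN (Masamune–Roush intramolecular Horner–Wadsworth–Emmons) closes ring B and returns to the route at 18.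

Step 7. n-BuLi may deprotonate the benzylic C–H next to oxygen, leading to a Wittig-type rearrangement, or the electron-rich benzylic alkynyl ether may be lost by ionisation. The fallback replaces the dichloroacetylene route by vinylic substitution and dehydrochlorination. It sets out from 10: NaH, then methyl 3,3-dichloroacrylate, THF, 0 °C gives the chloroacrylate ether F4. LiN(SiMe3)2, THF, −78 °C (α-deprotonation and anti β-elimination of chloride) then gives 13, where the route is rejoined.

Step 1. The electron-rich aldehyde may react sluggishly, with erosion of enantio- and syn-selectivity. The fallback uses stoichiometric reagent control in place of Brønsted acid catalysis (Brown crotylboration). It sets out from 1: (Z)-crotyldiisopinocampheylborane, prepared from cis-2-butene, n-BuLi/t-BuOK and the methoxydiisopinocampheylborane derived from (−)-α-pinene, with BF3·OEt2, THF, −78 °C, then NaOH/H2O2, should give 3 directly. No compound outside the list is made (F0).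

Further compounds
F1 | step 10 | methyl (2E)-2-[(3R,4S,5R)-3-(dimethoxymethyl)-4-methyl-3-(prop-2-en-1-yl)-5-(3,4,5-trimethoxyphenyl)oxolan-2-ylidene]acetate | C=CC[C@]1(C(OC)OC)/C(=C\C(=O)OC)O[C@@H](c2cc(OC)c(OC)c(OC)c2)[C@H]1C
F2 | step 10 | diethyl {(3E)-3-[(3R,4S,5R)-3-(dimethoxymethyl)-4-methyl-3-(prop-2-en-1-yl)-5-(3,4,5-trimethoxyphenyl)oxolan-2-ylidene]-1-methoxy-2-oxopropyl}phosphonate | C=CC[C@]1(C(OC)OC)/C(=C\C(=O)C(OC)P(=O)(OCC)OCC)O[C@@H](c2cc(OC)c(OC)c(OC)c2)[C@H]1C
F3 | step 10 | diethyl {(3E)-3-[(3R,4S,5R)-3-formyl-4-methyl-3-(prop-2-en-1-yl)-5-(3,4,5-trimethoxyphenyl)oxolan-2-ylidene]-1-methoxy-2-oxopropyl}phosphonate | C=CC[C@]1(C=O)/C(=C\C(=O)C(OC)P(=O)(OCC)OCC)O[C@@H](c2cc(OC)c(OC)c(OC)c2)[C@H]1C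
F4 | step 7 | methyl (2Z)-3-chloro-3-{[(1R,2S)-2-methyl-3-{[(triisopropylsilyl)oxy]methyl}-1-(3,4,5-trimethoxyphenyl)hex-5-en-1-yl]oxy}prop-2-enoate | COC(=O)/C=C(\Cl)O[C@@H](c1cc(OC)c(OC)c(OC)c1)[C@H](C(CC=C)CO[Si](C(C)C)(C(C)C)C(C)C)C
F0 | step 1 | none | none
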